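## The problem

The target **30**, (2S,4R,6S)-2-(4-hydroxy-3-methoxyphenyl)-6-[(1R)-1-hydroxy-2-(4-hydroxyphenyl)ethyl]oxan-4-ol, is a linear diarylheptanoid in which an oxygen bridges C1 and C5 of the chain into an oxane. The chain is numbered from the carbon bearing the guaiacyl ring (ring A, C1) to the methylene bearing the 4-hydroxyphenyl ring (ring B, C7); the stereocentres are then 1S, 3R, 5S and 6R. Across the ring oxygen, ring A at C1 and the side chain at C5 are trans. In the chair that keeps the C3 hydroxyl and the C5 side chain equatorial, ring A is therefore axial, so this is the less stable ring isomer. Any closure that equilibrates, or that passes through a benzylic cation or an oxocarbenium ion at C1, would drift to the 2,6-cis isomer. In open-chain terms the C3 and C5 oxygens are 1,3-anti and the C5 and C6 oxygens are erythro. C6 is next to C5 and can direct it, and the C5 oxygen can direct C3 through a six-membered transition state. C1 is too remote to be controlled by the other centres and must be set by a reagent. The C1–O bond is a p-hydroxybenzylic ether (prone to acid ionisation, quinone methide formation and hydrogenolysis), the phenols are oxidisable, and β-oxygenated ketone intermediates can eliminate or undergo retro-aldol cleavage. The enabling feature is the unit C3 carbinol / C4 methylene / C5–O: it is a masked β-hydroxy ketone, i.e. the opened form of a 2-isoxazoline (C3=N, N–O–C5) standing on a carbon (C5) whose neighbour C6 is an allylic ether carbon in the corresponding alkene.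

## Retrosynthesis

**Protecting groups (30 ⇐ 29 ⇐ 28).** The last two operations cut only O–S and O–CH2Ph bonds. The ring A phenol is carried from the first step as its tosylate: it protects the phenol and makes ring A electron-poor, which is what permits a bimolecular displacement at C1. The ring B phenol and the C3 and C6 oxygens are benzyl ethers, removed together by hydrogenolysis (**28** to **29**). This is done while ring A is still deactivated, so the cyclic benzylic C1–O bond is least prone to cleavage. The sulfonate is cleaved last (**29** to **30**).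

**Ring closure (28 ⇐ 25).** The oxane is opened at C1–O. Cutting O–C5 instead would require displacement at a hindered, β-oxygenated secondary carbon. Forming C1–O by hydride addition to a cyclic oxocarbenium ion would give the 2,6-cis ring. The chosen cut leads to acyclic hydroxy acetate **25**, in which C1 has the R configuration, opposite to the target. Mesylation (**26**), release of the C5 oxygen (**27**) and 6-exo-tet displacement with inversion then give the trans ring. The forward step must be a clean SN2 reaction; the tosyloxy group on ring A and a non-participating benzyl ether at C3 are there for that purpose.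

**C3 carbinol (25 ⇐ 24 ⇐ 23 ⇐ 21).** The C3 stereocentre is traced to ketone **21**. An Evans–Tishchenko reduction is preferred to an external hydride because it sets the 1,3-anti relationship from the C5 hydroxyl and, in the same event, differentiates the two oxygens: O5 becomes an acetate (the latent nucleophile) and O3 stays free (**23**). O3 is then benzylated (**24**) and the C1 silyl ether removed (**25**).

**Unmasking (21 ⇐ 19).** β-Hydroxy ketone **21** is the N–O cleavage product of isoxazoline **19**. Nothing is lost in simplicity, and the isoxazoline protects the aldol unit from retro-aldol chemistry until needed.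

**Key disconnection (19 ⇐ 18 + 16).** Cutting C3–C4 and O–C5 together divides **19** into nitrile oxide **18** (C1–C3) and allyl ether **16** (C4–C7), each with one stereocentre. An aldol cut of C4–C5 alone would need an α-alkoxy aldehyde and an acetate-type enolate, with weaker stereocontrol and a labile product. The cycloaddition forms both bonds and the C5 stereocentre under control of C6 through the inside-alkoxy transition state, which gives the erythro pair that the target needs. The forward reaction must be regioselective (normal for a monosubstituted alkene) and π-facially selective. The facial preference is expected to be only moderate for a C6 substituent that is a primary alkyl group; the threo isomer is removed at the isoxazoline stage.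

**C1–C3 fragment (18 ⇐ 8 ⇐ 7 ⇐ 5 ⇐ 4 ⇐ 2 ⇐ 1).** Nitrile oxide **18** is generated from aldoxime **8**, which comes from aldehyde **7**, the ozonolysis product of silyl ether **5**. The C1 stereocentre is set by reagent-controlled allylboration of O-tosylvanillin **2**, made from vanillin **1**, giving alcohol **4**.

**C4–C7 fragment (16 ⇐ 15 ⇐ 12 ⇐ 9 + 10).** Benzyl ether **16** comes from allylic alcohol **15**. Its vinyl group is a one-carbon homologation of the epoxide derived from chlorohydrin **12**, which is the copper-catalysed opening product of (R)-epichlorohydrin **10** by the Grignard reagent of bromide **9**. The C6 stereocentre is thus bought.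

## Roads not taken

Alternative 1: The ring is cut at O–C5 and C5 is made the electrophile. The precursor is trans-epoxy alcohol **A1**, with C1 already in its final S configuration. Under catalytic camphorsulfonic acid the C1 hydroxyl opens the epoxide at C5 (6-exo, inversion) to give oxane **A2** and frees the C6 hydroxyl in the same step. Its merit is real: the displacement occurs at a non-benzylic carbon, so ionisation at C1 does not arise in the bond-forming event, and the endgame is shorter. In the ring closure itself this road is at least as good as the chosen one. Its weak points are upstream. The (5R,6R)-epoxide has no allylic hydroxyl and must be made by reagent-controlled epoxidation of an unfunctionalised E-alkene. C1 and C3 also have to be set independently, and the C1–C7 chain still has to be assembled linearly. In addition, the acid acts on a benzylic alcohol attached to an electron-rich benzyl-protected ring A, where ionisation would scramble C1. The chosen plan sets against it a convergent union of two equal fragments and substrate control for two of the four centres (C5 from C6, C3 from C5).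

Alternative 2: C3 is introduced as a dithiane linchpin. Lithiated silyl dithiane **A3** opens aryl oxirane **A4** at its terminal carbon, an HMPA-triggered 1,4-Brook rearrangement moves silicon to the C1 oxygen, and the new anion opens epoxide **A5** to give **A6**. Hydrolysis of the dithiane in **A6** would give ketone **21** of the chosen route. The coupling forms two C–C bonds in one flask and creates no new stereocentre, so it has no diastereoselectivity question. In that respect it is better than a cycloaddition with moderate facial selectivity. However, the C5/C6 erythro relationship is not solved, only moved: **A5** is the erythro epoxide of alkene **16**, and peracid epoxidation of such an allyl ether is no better controlled than the cycloaddition. The aryl sulfonate in **A4** must also survive alkyllithium reagents and a dithiane anion. Removing the dithiane next to a β-hydroxy and a β-silyloxy group calls for oxidative or thiophilic reagents in the presence of electron-rich rings. Step count would be similar. The chosen plan sets C5 in the same step that joins the fragments.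

Alternative 3: C1 enters as an aroyl ester on the C5 oxygen (**A7**). Methylenation with Cp2Ti(CH2)(Cl)AlMe2 gives enol ether **A8**, and ring-closing metathesis with the C3 vinyl group (second-generation Grubbs catalyst) closes dihydropyran **A9**, forming C1=C2. The attractions are a cheap, achiral C1 building block and a robust ring closure that uses the C5 oxygen as ring oxygen. For this target the difficulty is the last stereocentre: C1 must then be created by adding hydrogen to the enol ether. Both undirected catalytic hydrogenation (from the face away from the C3 and C5 substituents) and ionic reduction (axial hydride to the oxocarbenium ion) lead to the 2,6-cis oxane. Only a hydrogenation directed by a free C3 hydroxyl, on an acid-sensitive aryl enol ether, could give the trans ring, and that is the least secure step imaginable for the final stereocentre. **A7** also already needs C3, C5 and C6 in place. This would be the better road to the 2,6-cis epimer; for the trans compound, the chosen plan's stereospecific inversion at C1 is the safer device.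

Key step: step 9

## Route

Remark on conventions: open-chain intermediates are named with the chain locants C1 (ring A carbon) to C7 defined above. The CIP label of C3 alternates (S or R) with the groups on O1 and O5 although its geometry never changes. Ts = 4-methylbenzenesulfonyl, TBS = tert-butyldimethylsilyl, Bn = benzyl.

Step 1
Reactants: 1 vanillin
Product: 2 O-tosylvanillin (4-formyl-2-methoxyphenyl 4-methylbenzenesulfonate)
Conditions: TsCl, Et3N, DMAP (cat.), CH2Cl2, 0 °C → rt
Reagents that add atoms: 4-toluenesulfonyl chloride, Cc1ccc(cc1)S(Cl)(=O)=O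
Why: Sulfonylation of the phenol; the tosylate protects the phenol for the whole route and is the electron-withdrawing group that later disfavours ionisation at C1.

Step 2
Reactants: 2 O-tosylvanillin
Product: 4 (R)-homoallylic alcohol 4-[(1R)-1-hydroxybut-3-en-1-yl]-2-methoxyphenyl 4-methylbenzenesulfonate, via borinic ester 3 (not isolated)
Conditions: (+)-Ipc2B(allyl) [(−)-α-pinene series], Et2O, −78 °C; then NaOH, H2O2, 0 °C → rt
Reagents that add atoms: (+)-B-allyldiisopinocampheylborane, C=CCB([C@H]1C[C@H]2C[C@@H]([C@@H]1C)C2(C)C)[C@H]1C[C@H]2C[C@@H]([C@@H]1C)C2(C)C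
Why: Brown allylboration through a closed chair transition state; the reagent of the (−)-α-pinene series adds allyl to the Re face of aryl aldehydes and should set C1 as R, the configuration opposite to the target, which is inverted in step 14.

Step 3
Reactants: 4 (R)-homoallylic alcohol
Product: 5 silyl ether 4-[(1R)-1-(tert-butyldimethylsilyloxy)but-3-en-1-yl]-2-methoxyphenyl 4-methylbenzenesulfonate
Conditions: TBSCl, imidazole, DMF, rt
Reagents that add atoms: tert-butyldimethylsilyl chloride, CC(C)(C)[Si](C)(C)Cl
Why: Standard silylation of a secondary benzylic alcohol; the silyl ether blocks O1 through oxidation, cycloaddition and reduction and is later removable with fluoride beside an acetate and benzyl ethers.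

Step 4
Reactants: 5 silyl ether
Product: 7 aldehyde (3R)-3-(tert-butyldimethylsilyloxy)-3-[3-methoxy-4-(tosyloxy)phenyl]propanal, via ozonide 6 (not isolated)
Conditions: O3, CH2Cl2, −78 °C; then PPh3, −78 °C → rt
Reagents that add atoms: ozone, [O-][O+]=O
Why: Ozonolysis of the terminal alkene with reductive work-up; the sulfonate-bearing arene is far less reactive towards ozone than the monosubstituted alkene, and C1 is untouched.

Step 5
Reactants: 7 aldehyde
Product: 8 aldoxime (E/Z) of 7
Conditions: NH2OH·HCl, NaOAc, EtOH/H2O, rt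
Reagents that add atoms: hydroxylamine hydrochloride, [NH3+]O.[Cl-]
Why: Buffered oxime condensation; both oxime isomers serve as nitrile oxide precursors, and the mild conditions avoid β-elimination of the silyloxy group.

Step 6
Reactants: 9 1-(benzyloxy)-4-bromobenzene; 10 (R)-epichlorohydrin
Product: 12 chlorohydrin (2R)-1-[4-(benzyloxy)phenyl]-3-chloropropan-2-ol, via aryl Grignard reagent 11 (not isolated)
Conditions: Mg, THF, rt → 40 °C; then CuI (10 mol %), 10, THF, −40 → 0 °C; aqueous work-up
Reagents that add atoms: none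
Why: Copper-catalysed opening of the epoxide by the aryl Grignard reagent at the unsubstituted carbon; the stereocentre of 10 is not involved and becomes C6.

Step 7
Reactants: 12 chlorohydrin
Product: 15 allylic alcohol (2R)-1-[4-(benzyloxy)phenyl]but-3-en-2-ol, via epoxide 13 (not isolated), via sulfonium betaine 14 (not isolated)
Conditions: Me3S+ I− (4 equiv), n-BuLi (3.9 equiv), THF, −20 °C → rt
Reagents that add atoms: trimethylsulfonium iodide, C[S+](C)C.[I-]
Why: Sulfonium ylide homologation with the Corey–Chaykovsky reagent in excess: the ylide first acts as base and closes 12 to epoxide 13, then opens it at the terminal carbon to betaine 14, and further base eliminates dimethyl sulfide to give the vinyl carbinol; the carbinol centre is untouched.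

Step 8
Reactants: 15 allylic alcohol
Product: 16 allyl ether 1-(benzyloxy)-4-[(2R)-2-(benzyloxy)but-3-en-1-yl]benzene
Conditions: NaH, BnBr, n-Bu4NI (cat.), THF, 0 °C → rt
Reagents that add atoms: benzyl bromide, BrCc1ccccc1
Why: Williamson etherification; the benzyl ether supplies the alkoxy group required by the inside-alkoxy transition state of step 9 and leaves with the other benzyl groups in step 15.

Step 9
Reactants: 8 aldoxime; 16 allyl ether
Product: 19 erythro isoxazoline (1R,5S,6R) 4-{(1R)-2-[(5S)-5-{(1R)-1-(benzyloxy)-2-[4-(benzyloxy)phenyl]ethyl}-4,5-dihydro-1,2-oxazol-3-yl]-1-(tert-butyldimethylsilyloxy)ethyl}-2-methoxyphenyl 4-methylbenzenesulfonate, via hydroximoyl chloride 17 (not isolated), via nitrile oxide 18 (not isolated)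
Conditions: aq. NaOCl (slow addition), Et3N (cat.), CH2Cl2, 0 °C → rt
Reagents that add atoms: none
Why: NaOCl chlorinates aldoxime 8 to hydroximoyl chloride 17, which loses HCl under the basic two-phase conditions to give nitrile oxide 18; slow addition keeps 18 dilute so that capture by 16 outruns dimerisation to the furoxan. The dipole adds to the vinyl group of 16 in a concerted, asynchronous Huisgen 1,3-dipolar cycloaddition; the closest known reaction type is nitrile oxide addition to chiral allyl ethers. The 4,5-dihydroisoxazole ring is closed in this single intermolecular [3+2] event, C3–C4 and O–C5 forming together, so no separate cyclisation mode has to be satisfied. Regiochemistry (oxygen to the substituted carbon C5, dipole carbon to terminal C4) is the normal outcome for monosubstituted alkenes on steric and frontier-orbital grounds. The only new stereocentre, C5, is controlled by allylic C6: in the favoured transition state the benzyloxy group lies inside, the 4-benzyloxybenzyl group anti to the incoming dipole and hydrogen outside, which places the new C5–O bond erythro to C6–O and gives (5S,6R). The selectivity needed is π-facial, and with a primary alkyl group at C6 the ether should secure it only moderately, so the threo isomer is expected as a minor product to be removed by chromatography here; O6 must stay etherified because a free or metal-bound hydroxyl would reverse the sense. C1 and C6 are not touched, and the aryl tosylate, silyl ether and benzyl ethers are inert to cold aqueous NaOCl.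

Step 10
Reactants: 19 erythro isoxazoline
Product: 21 β-hydroxy ketone (1R,5S,6R)-6-(benzyloxy)-7-[4-(benzyloxy)phenyl]-1-(tert-butyldimethylsilyloxy)-5-hydroxy-1-[3-methoxy-4-(tosyloxy)phenyl]heptan-3-one, via β-hydroxy imine 20 (not isolated)
Conditions: Mo(CO)6, MeCN/H2O, 80 °C
Reagents that add atoms: water, O
Why: Reductive N–O cleavage of the 2-isoxazoline by zerovalent molybdenum gives the β-hydroxy imine, hydrolysed in situ to the ketone; the neutral medium avoids retro-aldol cleavage and loss of the β-silyloxy group, and C5 keeps its configuration.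

Step 11
Reactants: 21 β-hydroxy ketone
Product: 23 anti-diol monoacetate (1R,3S,5S,6R)-6-(benzyloxy)-7-[4-(benzyloxy)phenyl]-1-(tert-butyldimethylsilyloxy)-3-hydroxy-1-[3-methoxy-4-(tosyloxy)phenyl]heptan-5-yl acetate, via samarium-bound hemiacetal 22 (not isolated)
Conditions: SmI2 (30 mol %), MeCHO (8 equiv), THF, −10 °C
Reagents that add atoms: acetaldehyde, CC=O
Why: Evans–Tishchenko reduction: the C5 hydroxyl forms a samarium-bound hemiacetal with acetaldehyde whose hydride is delivered intramolecularly to the C3 ketone through a chair-like six-membered transition state, setting C3 1,3-anti to C5; the same event acetylates O5 and leaves O3 free, which differentiates the two oxygens.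

Step 12
Reactants: 23 anti-diol monoacetate
Product: 24 C3 benzyl ether (1R,3S,5S,6R)-3,6-bis(benzyloxy)-7-[4-(benzyloxy)phenyl]-1-(tert-butyldimethylsilyloxy)-1-[3-methoxy-4-(tosyloxy)phenyl]heptan-5-yl acetate
Conditions: BnOC(=NH)CCl3, TfOH (5 mol %), CH2Cl2/cyclohexane, 0 °C
Reagents that add atoms: benzyl 2,2,2-trichloroacetimidate, N=C(OCc1ccccc1)C(Cl)(Cl)Cl
Why: Acid-catalysed O-benzylation with the trichloroacetimidate avoids the base that would cause acetyl migration or elimination; a benzyl ether at C3 cannot act as a neighbouring group when C1 is activated, and it leaves in the final hydrogenolysis.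

Step 13
Reactants: 24 C3 benzyl ether
Product: 25 C1 alcohol (1R,3R,5S,6R)-3,6-bis(benzyloxy)-7-[4-(benzyloxy)phenyl]-1-hydroxy-1-[3-methoxy-4-(tosyloxy)phenyl]heptan-5-yl acetate
Conditions: HF·pyridine, pyridine, THF, 0 °C → rt
Reagents that add atoms: none
Why: Fluoride cleavage of the silyl ether under buffered, slightly acidic conditions that leave the acetate, benzyl ethers and aryl sulfonate in place and do not promote acyl migration.

Step 14
Reactants: 25 C1 alcohol
Product: 28 protected 2,6-trans oxane 4-[(2S,4R,6S)-4-(benzyloxy)-6-{(1R)-1-(benzyloxy)-2-[4-(benzyloxy)phenyl]ethyl}oxan-2-yl]-2-methoxyphenyl 4-methylbenzenesulfonate, via mesylate 26 (not isolated), via hydroxy mesylate 27 (not isolated)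
Conditions: MsCl, Et3N, THF, −30 °C; then K2CO3, MeOH (THF/MeOH 2:1), −30 → 0 °C
Reagents that add atoms: none
Why: Intramolecular Williamson etherification: the only free hydroxyl (C1) is mesylated, methanolysis of the C5 acetate then frees O5, which displaces the benzylic mesylate by 6-exo-tet SN2 attack with inversion at C1 (R to S) to give the 2,6-trans oxane; the tosyloxy-substituted ring and the weakly ionising medium disfavour ionisation of the mesylate, and the C3 benzyl ether cannot participate.

Step 15
Reactants: 28 protected 2,6-trans oxane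
Product: 29 triol tosylate 4-[(2S,4R,6S)-4-hydroxy-6-[(1R)-1-hydroxy-2-(4-hydroxyphenyl)ethyl]oxan-2-yl]-2-methoxyphenyl 4-methylbenzenesulfonate
Conditions: H2 (1 atm), Pd(OH)2/C, EtOAc/MeOH, rt
Reagents that add atoms: none
Why: Catalytic hydrogenolysis of the aryl benzyl ether and the two secondary alkyl benzyl ethers; the cyclic benzylic C1–O bond is hindered and sits on an electron-poor ring and the aryl sulfonate is inert, so the ring should survive.

Step 16
Reactants: 29 triol tosylate
Product: 30 target (2S,4R,6S)-2-(4-hydroxy-3-methoxyphenyl)-6-[(1R)-1-hydroxy-2-(4-hydroxyphenyl)ethyl]oxan-4-ol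
Conditions: KOH, MeOH/H2O, 60 °C; then aq. NH4Cl to pH 6
Reagents that add atoms: none
Why: Saponification of the aryl sulfonate by hydroxide attack at sulfur releases the phenoxide; it is done last and at moderate temperature so that the p-hydroxybenzylic ether is exposed to base only briefly before neutralisation.

## Compound list

1 | vanillin (4-hydroxy-3-methoxybenzaldehyde) | COc1cc(C=O)ccc1O | starting material
2 | 4-formyl-2-methoxyphenyl 4-methylbenzenesulfonate (O-tosylvanillin) | COc1cc(C=O)ccc1OS(=O)(=O)c1ccc(C)cc1 | intermediate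
3 | (1R)-1-[3-methoxy-4-(tosyloxy)phenyl]but-3-en-1-yl diisopinocampheylborinate | COc1cc([C@H](OB([C@H]2C[C@H]3C[C@@H]([C@@H]2C)C3(C)C)[C@H]2C[C@H]3C[C@@H]([C@@H]2C)C3(C)C)CC=C)ccc1OS(=O)(=O)c1ccc(C)cc1 | intermediate
4 | 4-[(1R)-1-hydroxybut-3-en-1-yl]-2-methoxyphenyl 4-methylbenzenesulfonate | COc1cc([C@H](O)CC=C)ccc1OS(=O)(=O)c1ccc(C)cc1 | intermediate
5 | 4-[(1R)-1-(tert-butyldimethylsilyloxy)but-3-en-1-yl]-2-methoxyphenyl 4-methylbenzenesulfonate | COc1cc([C@H](O[Si](C)(C)C(C)(C)C)CC=C)ccc1OS(=O)(=O)c1ccc(C)cc1 | intermediate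
6 | 4-[(1R)-1-(tert-butyldimethylsilyloxy)-2-(1,2,4-trioxolan-3-yl)ethyl]-2-methoxyphenyl 4-methylbenzenesulfonate (secondary ozonide, both epimers at the trioxolane carbon) | COc1cc([C@H](O[Si](C)(C)C(C)(C)C)CC2OCOO2)ccc1OS(=O)(=O)c1ccc(C)cc1 | intermediate
7 | 4-[(1R)-1-(tert-butyldimethylsilyloxy)-3-oxopropyl]-2-methoxyphenyl 4-methylbenzenesulfonate | COc1cc([C@H](O[Si](C)(C)C(C)(C)C)CC=O)ccc1OS(=O)(=O)c1ccc(C)cc1 | intermediate
8 | 4-[(1R)-1-(tert-butyldimethylsilyloxy)-3-(hydroxyimino)propyl]-2-methoxyphenyl 4-methylbenzenesulfonate (E/Z) | COc1cc([C@H](O[Si](C)(C)C(C)(C)C)CC=NO)ccc1OS(=O)(=O)c1ccc(C)cc1 | intermediate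
9 | 1-(benzyloxy)-4-bromobenzene | Brc1ccc(OCc2ccccc2)cc1 | starting material
10 | (R)-epichlorohydrin [(2R)-2-(chloromethyl)oxirane] | ClC[C@H]1CO1 | starting material
11 | 4-(benzyloxy)phenylmagnesium bromide | Br[Mg]c1ccc(OCc2ccccc2)cc1 | intermediate
12 | (2R)-1-[4-(benzyloxy)phenyl]-3-chloropropan-2-ol | ClC[C@H](O)Cc1ccc(OCc2ccccc2)cc1 | intermediate
13 | (2R)-2-[4-(benzyloxy)benzyl]oxirane | C1O[C@@H]1Cc1ccc(OCc2ccccc2)cc1 | intermediate
14 | (2R)-1-[4-(benzyloxy)phenyl]-4-(dimethylsulfonio)butan-2-olate | C[S+](C)CC[C@H]([O-])Cc1ccc(OCc2ccccc2)cc1 | intermediate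
15 | (2R)-1-[4-(benzyloxy)phenyl]but-3-en-2-ol | C=C[C@H](O)Cc1ccc(OCc2ccccc2)cc1 | intermediate
16 | 1-(benzyloxy)-4-[(2R)-2-(benzyloxy)but-3-en-1-yl]benzene | C=C[C@H](OCc1ccccc1)Cc1ccc(OCc2ccccc2)cc1 | intermediate
17 | 4-[(1R)-1-(tert-butyldimethylsilyloxy)-3-chloro-3-(hydroxyimino)propyl]-2-methoxyphenyl 4-methylbenzenesulfonate | COc1cc([C@H](O[Si](C)(C)C(C)(C)C)CC(Cl)=NO)ccc1OS(=O)(=O)c1ccc(C)cc1 | intermediate
18 | (3R)-3-(tert-butyldimethylsilyloxy)-3-[3-methoxy-4-(tosyloxy)phenyl]propanenitrile N-oxide | COc1cc([C@H](O[Si](C)(C)C(C)(C)C)CC#[N+][O-])ccc1OS(=O)(=O)c1ccc(C)cc1 | intermediate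
19 | 4-{(1R)-2-[(5S)-5-{(1R)-1-(benzyloxy)-2-[4-(benzyloxy)phenyl]ethyl}-4,5-dihydro-1,2-oxazol-3-yl]-1-(tert-butyldimethylsilyloxy)ethyl}-2-methoxyphenyl 4-methylbenzenesulfonate (chain descriptors 1R,5S,6R; erythro C5/C6) | COc1cc([C@H](O[Si](C)(C)C(C)(C)C)CC2=NO[C@H]([C@H](OCc3ccccc3)Cc3ccc(OCc4ccccc4)cc3)C2)ccc1OS(=O)(=O)c1ccc(C)cc1 | intermediate
20 | (1R,5S,6R)-6-(benzyloxy)-7-[4-(benzyloxy)phenyl]-1-(tert-butyldimethylsilyloxy)-3-imino-1-[3-methoxy-4-(tosyloxy)phenyl]heptan-5-ol | COc1cc([C@H](O[Si](C)(C)C(C)(C)C)CC(=N)C[C@H](O)[C@H](OCc2ccccc2)Cc2ccc(OCc3ccccc3)cc2)ccc1OS(=O)(=O)c1ccc(C)cc1 | intermediate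
21 | (1R,5S,6R)-6-(benzyloxy)-7-[4-(benzyloxy)phenyl]-1-(tert-butyldimethylsilyloxy)-5-hydroxy-1-[3-methoxy-4-(tosyloxy)phenyl]heptan-3-one | COc1cc([C@H](O[Si](C)(C)C(C)(C)C)CC(=O)C[C@H](O)[C@H](OCc2ccccc2)Cc2ccc(OCc3ccccc3)cc2)ccc1OS(=O)(=O)c1ccc(C)cc1 | intermediate
22 | hemiacetal of 21 at O5 with acetaldehyde (present as its samarium alkoxide; epimers at the hemiacetal carbon) | COc1cc([C@H](O[Si](C)(C)C(C)(C)C)CC(=O)C[C@H](OC(C)O)[C@H](OCc2ccccc2)Cc2ccc(OCc3ccccc3)cc2)ccc1OS(=O)(=O)c1ccc(C)cc1 | intermediate
23 | (1R,3S,5S,6R)-6-(benzyloxy)-7-[4-(benzyloxy)phenyl]-1-(tert-butyldimethylsilyloxy)-3-hydroxy-1-[3-methoxy-4-(tosyloxy)phenyl]heptan-5-yl acetate | COc1cc([C@H](O[Si](C)(C)C(C)(C)C)C[C@@H](O)C[C@H](OC(C)=O)[C@H](OCc2ccccc2)Cc2ccc(OCc3ccccc3)cc2)ccc1OS(=O)(=O)c1ccc(C)cc1 | intermediate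
24 | (1R,3S,5S,6R)-3,6-bis(benzyloxy)-7-[4-(benzyloxy)phenyl]-1-(tert-butyldimethylsilyloxy)-1-[3-methoxy-4-(tosyloxy)phenyl]heptan-5-yl acetate | COc1cc([C@H](O[Si](C)(C)C(C)(C)C)C[C@@H](OCc2ccccc2)C[C@H](OC(C)=O)[C@H](OCc2ccccc2)Cc2ccc(OCc3ccccc3)cc2)ccc1OS(=O)(=O)c1ccc(C)cc1 | intermediate
25 | (1R,3R,5S,6R)-3,6-bis(benzyloxy)-7-[4-(benzyloxy)phenyl]-1-hydroxy-1-[3-methoxy-4-(tosyloxy)phenyl]heptan-5-yl acetate | COc1cc([C@H](O)C[C@@H](OCc2ccccc2)C[C@H](OC(C)=O)[C@H](OCc2ccccc2)Cc2ccc(OCc3ccccc3)cc2)ccc1OS(=O)(=O)c1ccc(C)cc1 | intermediate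
26 | (1R,3S,5S,6R)-3,6-bis(benzyloxy)-7-[4-(benzyloxy)phenyl]-1-(methanesulfonyloxy)-1-[3-methoxy-4-(tosyloxy)phenyl]heptan-5-yl acetate | COc1cc([C@H](OS(C)(=O)=O)C[C@@H](OCc2ccccc2)C[C@H](OC(C)=O)[C@H](OCc2ccccc2)Cc2ccc(OCc3ccccc3)cc2)ccc1OS(=O)(=O)c1ccc(C)cc1 | intermediate
27 | (1R,3S,5S,6R)-3,6-bis(benzyloxy)-7-[4-(benzyloxy)phenyl]-5-hydroxy-1-[3-methoxy-4-(tosyloxy)phenyl]heptyl methanesulfonate | COc1cc([C@H](OS(C)(=O)=O)C[C@@H](OCc2ccccc2)C[C@H](O)[C@H](OCc2ccccc2)Cc2ccc(OCc3ccccc3)cc2)ccc1OS(=O)(=O)c1ccc(C)cc1 | intermediate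
28 | 4-[(2S,4R,6S)-4-(benzyloxy)-6-{(1R)-1-(benzyloxy)-2-[4-(benzyloxy)phenyl]ethyl}oxan-2-yl]-2-methoxyphenyl 4-methylbenzenesulfonate | COc1cc([C@@H]2C[C@@H](OCc3ccccc3)C[C@@H]([C@H](OCc3ccccc3)Cc3ccc(OCc4ccccc4)cc3)O2)ccc1OS(=O)(=O)c1ccc(C)cc1 | intermediate
29 | 4-[(2S,4R,6S)-4-hydroxy-6-[(1R)-1-hydroxy-2-(4-hydroxyphenyl)ethyl]oxan-2-yl]-2-methoxyphenyl 4-methylbenzenesulfonate | COc1cc([C@@H]2C[C@@H](O)C[C@@H]([C@H](O)Cc3ccc(O)cc3)O2)ccc1OS(=O)(=O)c1ccc(C)cc1 | intermediate
30 | (2S,4R,6S)-2-(4-hydroxy-3-methoxyphenyl)-6-[(1R)-1-hydroxy-2-(4-hydroxyphenyl)ethyl]oxan-4-ol | COc1cc([C@@H]2C[C@@H](O)C[C@@H]([C@H](O)Cc3ccc(O)cc3)O2)ccc1O | target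

## Step count and risks

Total: 16 steps. Longest linear sequence: 13 steps (1–5, then 9–16, from vanillin); the second branch (steps 6–8) joins at step 9.

**Step 9 (key step).** The most likely failure is insufficient π-facial discrimination. The inside-alkoxy preference is modest when the C6 substituent is a primary alkyl group, so a sizeable share of threo isoxazoline may form and have to be separated. Dimerisation of the aliphatic nitrile oxide is the second loss channel.

Fallback, from alcohol **15** and oxime **8**, returning at **19**: the control element is changed from an ether to a magnesium alkoxide, which directs with high selectivity but in the threo sense, and C6 is corrected afterwards.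
- Mitsunobu inversion of **15** (4-nitrobenzoic acid, PPh3, DIAD) gives (2S)-1-[4-(benzyloxy)phenyl]but-3-en-2-yl 4-nitrobenzoate F1.
- Methanolysis (K2CO3, MeOH) gives the (S)-allylic alcohol F2.
- Oxime **8** is chlorinated with N-chlorosuccinimide to hydroximoyl chloride **17**, which is added slowly to the magnesium alkoxide of F2 (EtMgBr, i-PrOH, CH2Cl2, 0 °C). The metal-bound alkoxide delivers the dipole oxygen to its own face and should give the threo isoxazoline alcohol F3 (5S,6S).
- A second Mitsunobu inversion at C6 gives the erythro 4-nitrobenzoate F4.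
- Methanolysis gives the erythro isoxazoline alcohol F5.
- Benzylation (BnBr, Ag2O) returns **19**.

**Step 14.** The benzylic mesylate may ionise, be methanolysed or eliminate to the styrene before O5 is freed. Ionisation would erode the inversion and let the cis ring form. The cause is the intrinsic lability of secondary benzylic sulfonates, only partly offset by the tosyloxy group.

Fallback, from **25**, returning at **28**: no sulfonate is made. Methanolysis of the acetate (K2CO3, MeOH) gives the 1,5-diol F6, (1R,3R,5S,6R)-3,6-bis(benzyloxy)-7-[4-(benzyloxy)phenyl]-1-[3-methoxy-4-(tosyloxy)phenyl]heptane-1,5-diol. F6 is cyclodehydrated under Mitsunobu conditions (PPh3, DIAD, toluene, 0 °C). The two alkoxyphosphonium species interconvert, and closure should occur at the benzylic carbon, which is far more open to backside attack than the hindered, β-oxygenated C5, again with inversion at C1.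

**Step 12.** Acid-catalysed benzylation next to a β-acetate may be accompanied by acetyl migration from O5 to O3, partial loss of the silyl ether, or C-benzylation of ring B.

Fallback, from **23**, returning at **29**: the ether at C3 is abandoned.
- Acetylation (Ac2O, pyridine, DMAP) gives the diacetate F7.
- HF·pyridine gives the C1 alcohol F8.
- Mesylation gives the diacetate mesylate F9.
- K2CO3/MeOH removes both acetates to the dihydroxy mesylate F10, which closes through O5 (six-membered ring preferred over the oxetane from O3) to the oxane F11 with free C3 hydroxyl.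
- Hydrogenolysis as in step 15 gives **29**.

This is second choice because the C3 acetate could assist departure of the mesylate as a six-membered acyloxonium ion.

**Step 15.** Over-reduction, i.e. hydrogenolysis of the cyclic benzylic C1–O bond, or sluggish cleavage of the two secondary benzyl ethers that forces long exposure. Fallback, from **28** to **29** directly: Lewis-acid debenzylation with BCl3 and pentamethylbenzene as cation scavenger (CH2Cl2, −78 °C). It leaves the aryl methyl ether and the sulfonate intact and involves no metal surface.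

**Step 16.** Epimerisation at C1 by reversible ring opening through a quinone methide once the ring A phenoxide is formed in warm base; this would lead to the more stable cis ring. Fallback, from **29** to **30** directly: reductive S–O cleavage with Mg in MeOH at room temperature, an electron-transfer process that needs neither hydroxide nor heat.

## Further compounds

F1 | step 9 | (2S)-1-[4-(benzyloxy)phenyl]but-3-en-2-yl 4-nitrobenzoate | C=C[C@@H](OC(=O)c1ccc(cc1)[N+](=O)[O-])Cc1ccc(OCc2ccccc2)cc1
F2 | step 9 | (2S)-1-[4-(benzyloxy)phenyl]but-3-en-2-ol | C=C[C@@H](O)Cc1ccc(OCc2ccccc2)cc1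
F3 | step 9 | threo isoxazoline alcohol, 4-{(1R)-2-[(5S)-5-{(1S)-2-[4-(benzyloxy)phenyl]-1-hydroxyethyl}-4,5-dihydro-1,2-oxazol-3-yl]-1-(tert-butyldimethylsilyloxy)ethyl}-2-methoxyphenyl 4-methylbenzenesulfonate | COc1cc([C@H](O[Si](C)(C)C(C)(C)C)CC2=NO[C@H]([C@@H](O)Cc3ccc(OCc4ccccc4)cc3)C2)ccc1OS(=O)(=O)c1ccc(C)cc1
F4 | step 9 | erythro 4-nitrobenzoate, (1R)-2-[4-(benzyloxy)phenyl]-1-[(5S)-3-{(2R)-2-(tert-butyldimethylsilyloxy)-2-[3-methoxy-4-(tosyloxy)phenyl]ethyl}-4,5-dihydro-1,2-oxazol-5-yl]ethyl 4-nitrobenzoate | COc1cc([C@H](O[Si](C)(C)C(C)(C)C)CC2=NO[C@H]([C@H](OC(=O)c3ccc(cc3)[N+](=O)[O-])Cc3ccc(OCc4ccccc4)cc3)C2)ccc1OS(=O)(=O)c1ccc(C)cc1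
F5 | step 9 | erythro isoxazoline alcohol, 4-{(1R)-2-[(5S)-5-{(1R)-2-[4-(benzyloxy)phenyl]-1-hydroxyethyl}-4,5-dihydro-1,2-oxazol-3-yl]-1-(tert-butyldimethylsilyloxy)ethyl}-2-methoxyphenyl 4-methylbenzenesulfonate | COc1cc([C@H](O[Si](C)(C)C(C)(C)C)CC2=NO[C@H]([C@H](O)Cc3ccc(OCc4ccccc4)cc3)C2)ccc1OS(=O)(=O)c1ccc(C)cc1
F6 | step 14 | (1R,3R,5S,6R)-3,6-bis(benzyloxy)-7-[4-(benzyloxy)phenyl]-1-[3-methoxy-4-(tosyloxy)phenyl]heptane-1,5-diol | COc1cc([C@H](O)C[C@@H](OCc2ccccc2)C[C@H](O)[C@H](OCc2ccccc2)Cc2ccc(OCc3ccccc3)cc2)ccc1OS(=O)(=O)c1ccc(C)cc1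
F7 | step 12 | (1R,3S,5S,6R)-6-(benzyloxy)-7-[4-(benzyloxy)phenyl]-1-(tert-butyldimethylsilyloxy)-1-[3-methoxy-4-(tosyloxy)phenyl]heptane-3,5-diyl diacetate | COc1cc([C@H](O[Si](C)(C)C(C)(C)C)C[C@@H](OC(C)=O)C[C@H](OC(C)=O)[C@H](OCc2ccccc2)Cc2ccc(OCc3ccccc3)cc2)ccc1OS(=O)(=O)c1ccc(C)cc1
F8 | step 12 | (1R,3R,5S,6R)-6-(benzyloxy)-7-[4-(benzyloxy)phenyl]-1-hydroxy-1-[3-methoxy-4-(tosyloxy)phenyl]heptane-3,5-diyl diacetate | COc1cc([C@H](O)C[C@@H](OC(C)=O)C[C@H](OC(C)=O)[C@H](OCc2ccccc2)Cc2ccc(OCc3ccccc3)cc2)ccc1OS(=O)(=O)c1ccc(C)cc1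
F9 | step 12 | (1R,3S,5S,6R)-6-(benzyloxy)-7-[4-(benzyloxy)phenyl]-1-(methanesulfonyloxy)-1-[3-methoxy-4-(tosyloxy)phenyl]heptane-3,5-diyl diacetate | COc1cc([C@H](OS(C)(=O)=O)C[C@@H](OC(C)=O)C[C@H](OC(C)=O)[C@H](OCc2ccccc2)Cc2ccc(OCc3ccccc3)cc2)ccc1OS(=O)(=O)c1ccc(C)cc1
F10 | step 12 | (1R,3S,5S,6R)-6-(benzyloxy)-7-[4-(benzyloxy)phenyl]-3,5-dihydroxy-1-[3-methoxy-4-(tosyloxy)phenyl]heptyl methanesulfonate | COc1cc([C@H](OS(C)(=O)=O)C[C@@H](O)C[C@H](O)[C@H](OCc2ccccc2)Cc2ccc(OCc3ccccc3)cc2)ccc1OS(=O)(=O)c1ccc(C)cc1
F11 | step 12 | 4-[(2S,4R,6S)-6-{(1R)-1-(benzyloxy)-2-[4-(benzyloxy)phenyl]ethyl}-4-hydroxyoxan-2-yl]-2-methoxyphenyl 4-methylbenzenesulfonate | COc1cc([C@@H]2C[C@@H](O)C[C@@H]([C@H](OCc3ccccc3)Cc3ccc(OCc4ccccc4)cc3)O2)ccc1OS(=O)(=O)c1ccc(C)cc1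
F0 | step 15 | none | none
F0 | step 16 | none | none
A1 | alternative 1 | (1S,3R)-1-[4-(benzyloxy)-3-methoxyphenyl]-4-[(2R,3R)-3-(4-benzyloxybenzyl)oxiran-2-yl]-3-(tert-butyldimethylsilyloxy)butan-1-ol | COc1cc([C@@H](O)C[C@@H](O[Si](C)(C)C(C)(C)C)C[C@H]2O[C@@H]2Cc2ccc(OCc3ccccc3)cc2)ccc1OCc1ccccc1
A2 | alternative 1 | (1R)-2-[4-(benzyloxy)phenyl]-1-[(2S,4R,6S)-6-[4-(benzyloxy)-3-methoxyphenyl]-4-(tert-butyldimethylsilyloxy)oxan-2-yl]ethan-1-ol | COc1cc([C@@H]2C[C@@H](O[Si](C)(C)C(C)(C)C)C[C@@H]([C@H](O)Cc3ccc(OCc4ccccc4)cc3)O2)ccc1OCc1ccccc1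
A3 | alternative 2 | 2-(tert-butyldimethylsilyl)-1,3-dithiane | CC(C)(C)[Si](C)(C)C1SCCCS1
A4 | alternative 2 | 2-methoxy-4-[(2S)-oxiran-2-yl]phenyl 4-methylbenzenesulfonate | COc1cc([C@H]2CO2)ccc1OS(=O)(=O)c1ccc(C)cc1
A5 | alternative 2 | (2S)-2-{(1R)-1-(benzyloxy)-2-[4-(benzyloxy)phenyl]ethyl}oxirane | C1O[C@@H]1[C@H](OCc1ccccc1)Cc1ccc(OCc2ccccc2)cc1
A6 | alternative 2 | C1–C7 chain with a 1,3-dithiane at C3: 4-{(1R)-2-[2-{(2S,3R)-3-(benzyloxy)-4-[4-(benzyloxy)phenyl]-2-hydroxybutyl}-1,3-dithian-2-yl]-1-(tert-butyldimethylsilyloxy)ethyl}-2-methoxyphenyl 4-methylbenzenesulfonate | COc1cc([C@H](O[Si](C)(C)C(C)(C)C)CC2(C[C@H](O)[C@H](OCc3ccccc3)Cc3ccc(OCc4ccccc4)cc3)SCCCS2)ccc1OS(=O)(=O)c1ccc(C)cc1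
A7 | alternative 3 | (3S,5S,6R)-7-[4-(benzyloxy)phenyl]-3,6-bis(tert-butyldimethylsilyloxy)hept-1-en-5-yl 4-(benzyloxy)-3-methoxybenzoate | COc1cc(C(=O)O[C@@H](C[C@H](O[Si](C)(C)C(C)(C)C)C=C)[C@H](O[Si](C)(C)C(C)(C)C)Cc2ccc(OCc3ccccc3)cc2)ccc1OCc1ccccc1
A8 | alternative 3 | enol ether from A7: 1-(benzyloxy)-4-{1-[(3S,5S,6R)-7-[4-(benzyloxy)phenyl]-3,6-bis(tert-butyldimethylsilyloxy)hept-1-en-5-yloxy]ethenyl}-2-methoxybenzene | COc1cc(C(=C)O[C@@H](C[C@H](O[Si](C)(C)C(C)(C)C)C=C)[C@H](O[Si](C)(C)C(C)(C)C)Cc2ccc(OCc3ccccc3)cc2)ccc1OCc1ccccc1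
A9 | alternative 3 | (2S,4S)-6-[4-(benzyloxy)-3-methoxyphenyl]-2-{(1R)-2-[4-(benzyloxy)phenyl]-1-(tert-butyldimethylsilyloxy)ethyl}-4-(tert-butyldimethylsilyloxy)-3,4-dihydro-2H-pyran | COc1cc(C2=C[C@@H](O[Si](C)(C)C(C)(C)C)C[C@@H]([C@H](O[Si](C)(C)C(C)(C)C)Cc3ccc(OCc4ccccc4)cc3)O2)ccc1OCc1ccccc1
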